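Carotenoid numbering is used: ring A is C1–C6, the chain is C7–C15 and C15'–C7', ring B is C1'–C6'.

**Plan**

1. Retrosynthesis: C7'–C8' is cut together with the ring B bond C1'–C6', giving a C30 polyenyl iodide, an acyclic C10 enyne and a hydride. Further cuts are C10=C11 and C10'=C11' (two olefinations), C7–C8 with C1–C6 (the same event on ring A) and C15–C15' (alkenyl homocoupling).
2. Enabling feature: in ring B the exocyclic alkene carbon C6' is bonded to the CMe2 carbon C1' (likewise C6 and C1 in ring A). This is the retron of syn alkenylpalladation of a C6'≡C7' alkyne, 6-exo Heck closure onto an isopropenyl group and hydride capture of the neopentyl palladium, which has no β-hydrogen. The syn addition fixes C8' cis to C1'.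
3. Forward order: ring A is closed first with a C4 iodophosphonate. The C12 dialdehyde core comes from hydrozirconation and copper-induced homocoupling, and two olefinations give the all-E C30 iodide. Ring B is closed in the same operation that joins it to the chain, and fluoride frees the triol.
4. Stereochemistry: C3 comes from a reagent-controlled methallylboration of a (Z)-enynal. C5' comes from a Sharpless epoxidation and C3' from a Felkin-matched methallylboration, after which directed hydride opens the epoxide. Chain alkenes come from the enynol building blocks, syn methylalumination, syn hydrozirconation and E-selective olefinations; both exocyclic alkenes come from the syn carbopalladation.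

Key step: step 19

Assumption: (2E)- and (2Z)-3-methylpent-2-en-4-yn-1-ol are used as the commercial single isomers; a commercial E/Z mixture would first be separated by distillation.

**Route**

Step 1
Reactants: 1 prop-2-yn-1-ol
Product: 3 (2E)-3-iodo-2-methylprop-2-en-1-ol, via alkenylalane 2 (not isolated)
Conditions: Me3Al (3 equiv), Cp2ZrCl2 (0.25 equiv), CH2Cl2, 0 → 23 °C; then I2, THF, −30 → 0 °C; aq. potassium sodium tartrate
Reagents that add atoms: trimethylaluminium, C[Al](C)C; iodine, II
Why: Zirconium-catalysed methylalumination of the terminal alkyne is a syn addition that puts the methyl group on the internal carbon, and iodinolysis of the C–Al bond with retention should give the E iodide.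

Step 2
Reactants: 3 (2E)-3-iodo-2-methylprop-2-en-1-ol
Product: 4 (1E)-3-bromo-1-iodo-2-methylprop-1-ene
Conditions: CBr4, PPh3, CH2Cl2, 0 °C
Reagents that add atoms: tetrabromomethane, BrC(Br)(Br)Br
Why: Appel bromination of a primary allylic alcohol runs under neutral conditions that leave the alkenyl iodide and its geometry untouched.

Step 3
Reactants: 4 (1E)-3-bromo-1-iodo-2-methylprop-1-ene
Product: 5 diethyl [(2E)-3-iodo-2-methylprop-2-en-1-yl]phosphonate
Conditions: P(OEt)3 (neat), 90 °C
Reagents that add atoms: triethyl phosphite, CCOP(OCC)OCC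
Why: Michaelis–Arbuzov reaction of the primary allylic bromide, in which the alkenyl iodide stays inert because no metal catalyst is present.

Step 4
Reactants: 6 (2Z)-3-methylpent-2-en-4-yn-1-ol
Product: 7 (2Z)-3-methylpent-2-en-4-ynal
Conditions: activated MnO2, CH2Cl2, 0 °C, dark; filtered solution used at once
Reagents that add atoms: none
Why: Heterogeneous MnO2 oxidation of an allylic alcohol is neutral and should keep the Z geometry of the sensitive enynal.

Step 5
Reactants: 7 (2Z)-3-methylpent-2-en-4-ynal
Product: 9 (4S,5Z)-2,6-dimethylocta-1,5-dien-7-yn-4-ol, via borinate 8 (not isolated)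
Conditions: B-(2-methylallyl)diisopinocampheylborane of the (+)-α-pinene series (from (−)-Ipc2BOMe), Et2O, −78 °C; then NaOH, H2O2, 0 → 23 °C
Reagents that add atoms: B-(2-methylallyl)diisopinocampheylborane ((+)-α-pinene series), CC(=C)CB([C@@H]1C[C@@H]2C[C@H]([C@H]1C)C2(C)C)[C@@H]1C[C@@H]2C[C@H]([C@H]1C)C2(C)C
Why: Brown asymmetric methallylboration through a chair transition state, in which the (+)-α-pinene-derived reagent should deliver the methallyl group to the Si face of the aldehyde and so set C3 as S, while the low temperature preserves the Z alkene.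

Step 6
Reactants: 9 (4S,5Z)-2,6-dimethylocta-1,5-dien-7-yn-4-ol
Product: 10 tert-butyl{[(4S,5Z)-2,6-dimethylocta-1,5-dien-7-yn-4-yl]oxy}dimethylsilane
Conditions: t-BuMe2SiCl, imidazole, DMF, 23 °C
Reagents that add atoms: tert-butyldimethylsilyl chloride, CC(C)(C)[Si](C)(C)Cl
Why: Standard silylation of a secondary alcohol gives an ether that survives the palladium and strong-base steps that follow.

Step 7
Reactants: 10 tert-butyl{[(4S,5Z)-2,6-dimethylocta-1,5-dien-7-yn-4-yl]oxy}dimethylsilane; 5 diethyl [(2E)-3-iodo-2-methylprop-2-en-1-yl]phosphonate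
Product: 11 diethyl {(2E)-4-[(1E,4S)-4-(tert-butyldimethylsilyloxy)-2,6,6-trimethylcyclohex-2-en-1-ylidene]-2-methylbut-2-en-1-yl}phosphonate (ring A with C7–C10)
Conditions: Pd(OAc)2 (10 mol %), PPh3 (20 mol %), HCO2Na (1.5 equiv), Bu4NCl, DMF, 60 °C
Reagents that add atoms: none
Why: Proposed new method: the alkenylpalladium iodide formed from 5 and zerovalent palladium should add syn across the terminal alkyne of 10 (alkenyl group to the unhindered C7, palladium to C6), the dienylpalladium should then insert the isopropenyl group 6-exo-trig to close ring A and make the quaternary C1, and the neopentylpalladium so formed, which has no β-hydrogen, should be reduced by formate to the second C1 methyl group, so that the syn addition alone places C8 cis to C1 (6E) while C3 is untouched; the closest known reaction types are the formate-terminated hydroalkenylation of alkynes with alkenyl halides and the intramolecular Heck cyclisation with hydride capture.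

Step 8
Reactants: 12 (2E)-3-methylpent-2-en-4-yn-1-ol
Product: 13 tert-butyldimethyl{[(2E)-3-methylpent-2-en-4-yn-1-yl]oxy}silane
Conditions: t-BuMe2SiCl, imidazole, DMF, 23 °C
Reagents that add atoms: tert-butyldimethylsilyl chloride, CC(C)(C)[Si](C)(C)Cl
Why: Silylation masks the hydroxyl group, which would otherwise consume Cp2Zr(H)Cl in the next step.

Step 9
Reactants: 13 tert-butyldimethyl{[(2E)-3-methylpent-2-en-4-yn-1-yl]oxy}silane (two molecules)
Product: 15 (2E,4E,6E,8E)-1,10-bis(tert-butyldimethylsilyloxy)-3,8-dimethyldeca-2,4,6,8-tetraene, via alkenylzirconocene chloride 14 (not isolated)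
Conditions: Cp2Zr(H)Cl (1.1 equiv), THF, 23 °C; then CuCl (1 equiv), 23 → 40 °C
Reagents that add atoms: none
Why: Hydrozirconation of the terminal alkyne is a syn addition with zirconium at the terminus, and the copper monochloride-induced homocoupling of alkenylzirconocenes proceeds with retention, so the symmetric all-E tetraene with the C15–C15' bond should result.

Step 10
Reactants: 15 (2E,4E,6E,8E)-1,10-bis(tert-butyldimethylsilyloxy)-3,8-dimethyldeca-2,4,6,8-tetraene
Product: 16 (2E,4E,6E,8E)-3,8-dimethyldeca-2,4,6,8-tetraene-1,10-diol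
Conditions: Bu4NF, THF, 0 → 23 °C
Reagents that add atoms: none
Why: Fluoride cleavage of the two primary silyl ethers is a standard deprotection that does not touch the tetraene.

Step 11
Reactants: 16 (2E,4E,6E,8E)-3,8-dimethyldeca-2,4,6,8-tetraene-1,10-diol
Product: 17 (2E,4E,6E,8E)-3,8-dimethyldeca-2,4,6,8-tetraenedial
Conditions: activated MnO2, CH2Cl2, 23 °C, dark
Reagents that add atoms: none
Why: MnO2 oxidation of the two allylic alcohols should stop at the dialdehyde and leave the alkene geometry intact.

Step 12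
Reactants: 17 (2E,4E,6E,8E)-3,8-dimethyldeca-2,4,6,8-tetraenedial (3 equiv); 5 diethyl [(2E)-3-iodo-2-methylprop-2-en-1-yl]phosphonate
Product: 18 (2E,4E,6E,8E,10E,12E)-13-iodo-3,8,12-trimethyltrideca-2,4,6,8,10,12-hexaenal
Conditions: 5, NaN(SiMe3)2, THF, −78 °C; then 17 (3 equiv), −78 → 0 °C, dark; excess 17 recovered
Reagents that add atoms: none
Why: Horner–Wadsworth–Emmons olefination with an allylic phosphonate anion is E-selective (new C10'=C11' bond), and the excess of the symmetric dialdehyde should hold the reaction at mono-olefination.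

Step 13
Reactants: 11 diethyl {(2E)-4-[(1E,4S)-4-(tert-butyldimethylsilyloxy)-2,6,6-trimethylcyclohex-2-en-1-ylidene]-2-methylbut-2-en-1-yl}phosphonate; 18 (2E,4E,6E,8E,10E,12E)-13-iodo-3,8,12-trimethyltrideca-2,4,6,8,10,12-hexaenal
Product: 19 tert-butyl({(1S,4E)-4-[(2E,4E,6E,8E,10E,12E,14E,16E)-17-iodo-3,7,12,16-tetramethylheptadeca-2,4,6,8,10,12,14,16-octaen-1-ylidene]-3,5,5-trimethylcyclohex-2-en-1-yl}oxy)dimethylsilane (ring A with C7–C15 and C15'–C8', iodine on C8')
Conditions: 11, NaN(SiMe3)2, THF, −78 °C; then 18, −78 → 0 °C, dark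
Reagents that add atoms: none
Why: Horner–Wadsworth–Emmons olefination at the α-carbon of the C14 phosphonate anion should form the E C10=C11 alkene, as with the C15 phosphonates used for retinoids.

Step 14
Reactants: 12 (2E)-3-methylpent-2-en-4-yn-1-ol
Product: 20 [(2R,3R)-3-ethynyl-3-methyloxiran-2-yl]methanol
Conditions: Ti(OiPr)4 (10 mol %), D-(−)-diethyl tartrate (12 mol %), t-BuOOH, 4 Å molecular sieves, CH2Cl2, −20 °C
Reagents that add atoms: tert-butyl hydroperoxide, CC(C)(C)OO
Why: Sharpless asymmetric epoxidation of the trisubstituted allylic alcohol, in which the D-(−)-tartrate catalyst should deliver oxygen to the face that gives the (2R,3R)-epoxide and thereby fixes C5'.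

Step 15
Reactants: 20 [(2R,3R)-3-ethynyl-3-methyloxiran-2-yl]methanol
Product: 21 (2S,3R)-3-ethynyl-3-methyloxirane-2-carbaldehyde
Conditions: Dess–Martin periodinane, NaHCO3, CH2Cl2, 0 °C; solution used at once
Reagents that add atoms: none
Why: Buffered Dess–Martin oxidation should give the epoxy aldehyde without epimerisation or epoxide opening.

Step 16
Reactants: 21 (2S,3R)-3-ethynyl-3-methyloxirane-2-carbaldehyde
Product: 23 (1R)-1-[(2R,3R)-3-ethynyl-3-methyloxiran-2-yl]-3-methylbut-3-en-1-ol, via borinate 22 (not isolated)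
Conditions: B-(2-methylallyl)diisopinocampheylborane of the (−)-α-pinene series (from (+)-Ipc2BOMe), Et2O, −78 °C; then NaOH, H2O2, 0 °C
Reagents that add atoms: B-(2-methylallyl)diisopinocampheylborane ((−)-α-pinene series), CC(=C)CB([C@H]1C[C@H]2C[C@@H]([C@@H]1C)C2(C)C)[C@H]1C[C@H]2C[C@@H]([C@@H]1C)C2(C)C
Why: Brown asymmetric methallylboration in which the (−)-α-pinene-derived reagent attacks the Re face, which is also the Felkin–Anh face of the α,β-epoxy aldehyde (matched pair), and should set C3' as R.

Step 17
Reactants: 23 (1R)-1-[(2R,3R)-3-ethynyl-3-methyloxiran-2-yl]-3-methylbut-3-en-1-ol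
Product: 24 (4R,6S)-2,6-dimethyloct-1-en-7-yne-4,6-diol
Conditions: NaAlH2(OCH2CH2OMe)2 (2.5 equiv), THF, −20 → 0 °C; aq. potassium sodium tartrate
Reagents that add atoms: none
Why: Hydroxyl-directed hydride opening of a 2,3-epoxy alcohol, in which the aluminium alkoxide at C3' delivers hydride to the adjacent epoxide carbon C4', so the anti 1,3-diol should form with the tertiary C5'–O bond and its configuration intact.

Step 18
Reactants: 24 (4R,6S)-2,6-dimethyloct-1-en-7-yne-4,6-diol
Product: 25 (4R,6S)-2,6-dimethyl-4,6-bis(triethylsilyloxy)oct-1-en-7-yne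
Conditions: Et3SiOSO2CF3, 2,6-lutidine, CH2Cl2, −78 → 0 °C
Reagents that add atoms: triethylsilyl trifluoromethanesulfonate, CC[Si](CC)(CC)OS(=O)(=O)C(F)(F)F
Why: The silyl triflate silylates both the secondary and the tertiary propargylic hydroxyl groups, and the ethers keep alkoxides away from palladium in the key step.

Step 19
Reactants: 19 ring A C30 polyenyl iodide (iodine on C8'); 25 (4R,6S)-2,6-dimethyl-4,6-bis(triethylsilyloxy)oct-1-en-7-yne (1.3 equiv)
Product: 26 (3S,3'R,5'S,6E,6'E)-3-O-(tert-butyldimethylsilyl)-3',5'-bis-O-(triethylsilyl)-4,5'-retro-β,β-carotene-3,3',5'-triol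
Conditions: Pd(OAc)2 (10 mol %), PPh3 (20 mol %), HCO2Na (1.5 equiv), Bu4NCl, DMF, 50 °C, dark, argon
Reagents that add atoms: none
Why: Proposed new method: zerovalent palladium should insert into the C8'–I bond of 19, the polyenylpalladium iodide should add syn across the terminal alkyne of 25 with the polyenyl group going to the unhindered C7' and palladium to C6' beside the quaternary C5', the isopropenyl group should insert into the C6'–Pd bond, and the neopentylpalladium (no β-hydrogen) should be reduced by formate-derived hydride. The closest known reaction types are the formate-terminated hydroalkenylation of alkynes with alkenyl halides and the cyclisation–hydride-capture (reductive Heck) cascades that build quaternary carbons. Ring B closes in the 6-exo-trig mode, and the second C1' methyl group arises from the former CH2= carbon. No stereocentre is formed: the C6'=C7' geometry follows from the syn addition, which keeps C8' cis to palladium and therefore cis to C1' once C1' takes the place of the metal, and C3' and C5' are carried through from 25. The step needs alkyne insertion to outrun formate reduction of the polyenylpalladium iodide, and ring closure to outrun reduction or E/Z isomerisation of the alkenylpalladium. The terminal alkyne (fast, regioselective insertion), the six-membered exo closure and the absence of a β-hydrogen in the last intermediate are the features that should secure this.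

Step 20
Reactants: 26 tris-silyl ether of the target
Product: 27 (3S,3'R,5'S,6E,6'E)-4,5'-retro-β,β-carotene-3,3',5'-triol (target)
Conditions: Bu4NF (6 equiv), THF, 0 → 23 °C, dark, argon
Reagents that add atoms: none
Why: Fluoride desilylation removes the three silyl ethers under non-acidic conditions that the tertiary allylic alcohol and the retro-polyene should tolerate.

**Compound list**

1 | prop-2-yn-1-ol | C#CCO | starting material
2 | dimethyl[(1E)-3-(dimethylalumanyloxy)-2-methylprop-1-en-1-yl]alumane | C[Al](C)/C=C(\C)CO[Al](C)C | intermediate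
3 | (2E)-3-iodo-2-methylprop-2-en-1-ol | OC/C(C)=C/I | intermediate
4 | (1E)-3-bromo-1-iodo-2-methylprop-1-ene | BrC/C(C)=C/I | intermediate
5 | diethyl [(2E)-3-iodo-2-methylprop-2-en-1-yl]phosphonate | CCOP(=O)(OCC)C/C(C)=C/I | intermediate
6 | (2Z)-3-methylpent-2-en-4-yn-1-ol | C#C/C(C)=C\CO | starting material
7 | (2Z)-3-methylpent-2-en-4-ynal | C#C/C(C)=C\C=O | intermediate
8 | (4S,5Z)-2,6-dimethylocta-1,5-dien-7-yn-4-yl bis(isopinocampheyl)borinate ((+)-α-pinene series) | CC(=C)C[C@H](OB([C@@H]1C[C@@H]2C[C@H]([C@H]1C)C2(C)C)[C@@H]1C[C@@H]2C[C@H]([C@H]1C)C2(C)C)/C=C(/C)C#C | intermediate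
9 | (4S,5Z)-2,6-dimethylocta-1,5-dien-7-yn-4-ol | CC(=C)C[C@H](O)/C=C(/C)C#C | intermediate
10 | tert-butyl{[(4S,5Z)-2,6-dimethylocta-1,5-dien-7-yn-4-yl]oxy}dimethylsilane | CC(=C)C[C@H](O[Si](C)(C)C(C)(C)C)/C=C(/C)C#C | intermediate
11 | diethyl {(2E)-4-[(1E,4S)-4-(tert-butyldimethylsilyloxy)-2,6,6-trimethylcyclohex-2-en-1-ylidene]-2-methylbut-2-en-1-yl}phosphonate | CC1=C[C@@H](O[Si](C)(C)C(C)(C)C)CC(C)(C)\C1=C/C=C(\C)CP(=O)(OCC)OCC | intermediate
12 | (2E)-3-methylpent-2-en-4-yn-1-ol | C#C/C(C)=C/CO | starting material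
13 | tert-butyldimethyl{[(2E)-3-methylpent-2-en-4-yn-1-yl]oxy}silane | C#C/C(C)=C/CO[Si](C)(C)C(C)(C)C | intermediate
14 | chloridobis(cyclopentadienyl)[(1E,3E)-5-(tert-butyldimethylsilyloxy)-3-methylpenta-1,3-dien-1-yl]zirconium (cyclopentadienyl rings drawn σ-bonded in the SMILES) | Cl[Zr](/C=C/C(C)=C/CO[Si](C)(C)C(C)(C)C)(C1C=CC=C1)C1C=CC=C1 | intermediate
15 | (2E,4E,6E,8E)-1,10-bis(tert-butyldimethylsilyloxy)-3,8-dimethyldeca-2,4,6,8-tetraene | CC(C)(C)[Si](C)(C)OC/C=C(C)/C=C/C=C/C(C)=C/CO[Si](C)(C)C(C)(C)C | intermediate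
16 | (2E,4E,6E,8E)-3,8-dimethyldeca-2,4,6,8-tetraene-1,10-diol | OC/C=C(C)/C=C/C=C/C(C)=C/CO | intermediate
17 | (2E,4E,6E,8E)-3,8-dimethyldeca-2,4,6,8-tetraenedial | O=C/C=C(C)/C=C/C=C/C(C)=C/C=O | intermediate
18 | (2E,4E,6E,8E,10E,12E)-13-iodo-3,8,12-trimethyltrideca-2,4,6,8,10,12-hexaenal | O=C/C=C(C)/C=C/C=C/C(C)=C/C=C/C(C)=C/I | intermediate
19 | tert-butyl({(1S,4E)-4-[(2E,4E,6E,8E,10E,12E,14E,16E)-17-iodo-3,7,12,16-tetramethylheptadeca-2,4,6,8,10,12,14,16-octaen-1-ylidene]-3,5,5-trimethylcyclohex-2-en-1-yl}oxy)dimethylsilane | CC1=C[C@@H](O[Si](C)(C)C(C)(C)C)CC(C)(C)\C1=C/C=C(C)/C=C/C=C(C)/C=C/C=C/C(C)=C/C=C/C(C)=C/I | intermediate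
20 | [(2R,3R)-3-ethynyl-3-methyloxiran-2-yl]methanol | C#C[C@@]1(C)O[C@@H]1CO | intermediate
21 | (2S,3R)-3-ethynyl-3-methyloxirane-2-carbaldehyde | C#C[C@@]1(C)O[C@@H]1C=O | intermediate
22 | (1R)-1-[(2R,3R)-3-ethynyl-3-methyloxiran-2-yl]-3-methylbut-3-en-1-yl bis(isopinocampheyl)borinate ((−)-α-pinene series) | C#C[C@@]1(C)O[C@@H]1[C@H](OB([C@H]1C[C@H]2C[C@@H]([C@@H]1C)C2(C)C)[C@H]1C[C@H]2C[C@@H]([C@@H]1C)C2(C)C)CC(C)=C | intermediate
23 | (1R)-1-[(2R,3R)-3-ethynyl-3-methyloxiran-2-yl]-3-methylbut-3-en-1-ol | C#C[C@@]1(C)O[C@@H]1[C@H](O)CC(C)=C | intermediate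
24 | (4R,6S)-2,6-dimethyloct-1-en-7-yne-4,6-diol | C#C[C@@](C)(O)C[C@H](O)CC(C)=C | intermediate
25 | (4R,6S)-2,6-dimethyl-4,6-bis(triethylsilyloxy)oct-1-en-7-yne | C#C[C@@](C)(O[Si](CC)(CC)CC)C[C@H](O[Si](CC)(CC)CC)CC(C)=C | intermediate
26 | (3S,3'R,5'S,6E,6'E)-3-O-(tert-butyldimethylsilyl)-3',5'-bis-O-(triethylsilyl)-4,5'-retro-β,β-carotene-3,3',5'-triol | CC1=C[C@@H](O[Si](C)(C)C(C)(C)C)CC(C)(C)\C1=C/C=C(C)/C=C/C=C(C)/C=C/C=C/C(C)=C/C=C/C(C)=C/C=C1\C(C)(C)C[C@@H](O[Si](CC)(CC)CC)C[C@]1(C)O[Si](CC)(CC)CC | intermediate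
27 | (3S,3'R,5'S,6E,6'E)-4,5'-retro-β,β-carotene-3,3',5'-triol | CC1=C[C@@H](O)CC(C)(C)\C1=C/C=C(C)/C=C/C=C(C)/C=C/C=C/C(C)=C/C=C/C(C)=C/C=C1\C(C)(C)C[C@@H](O)C[C@]1(C)O | target

**Step count and risks**

Total step count: 20 steps. Longest linear sequence: 8 steps (steps 8, 9, 10, 11, 12, 13, 19, 20, from 12 to 27).

Steps most likely to fail:

Step 19 (key step, proposed method). Formate may reduce the polyenylpalladium iodide before the alkyne inserts, the terminal C–H may be alkynylated directly, or the hindered alkenylpalladium may isomerise (E/Z) or be reduced before the ring closes. The fallback sets out from 25 and 19 and comes back to the route at 26; it runs the three events as separate known reactions. Bromoboration of the terminal alkyne of 25 with B-bromo-9-borabicyclo[3.3.1]nonane (CH2Cl2, 0 °C; syn addition, bromine to the internal carbon) would give the (Z)-2-bromoalkenylborane of ring B F1, used without isolation. Suzuki–Miyaura coupling of its C–B bond with the iodide 19 (Pd(PPh3)4, aq. K3PO4, THF, 23 °C) would give the acyclic 6'-bromo polyene F2, in which C8' is cis to bromine. Reductive 6-exo Heck cyclisation of F2 (Pd(OAc)2, PPh3, HCO2Na, DMF, 60 °C) would replace bromine by C1' with retention and give 26.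

Step 7 (proposed method). The same competing processes may occur on the small partner, and the neopentylpalladium may add 3-exo to the new exocyclic alkene instead of being reduced. The fallback sets out from 10 and 5 and comes back at 11. Bromoboration of 10 with B-bromo-9-borabicyclo[3.3.1]nonane (CH2Cl2, 0 °C) would give the (Z)-2-bromodienylborane of ring A F3, used without isolation. Suzuki–Miyaura coupling with 5 (Pd(PPh3)4, aq. K3PO4, THF) would give the bromotetraene phosphonate F4, and its reductive 6-exo Heck cyclisation (Pd(OAc)2, PPh3, HCO2Na, DMF, 60 °C) would give 11.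

Step 17. Hydroalumination of the propargylic alkoxide, or hydride attack at the alkyne terminus with allene formation, may compete with the directed epoxide opening.

**Further compounds**

F1 | step 19 | 9-[(1Z,3S,5R)-2-bromo-3,7-dimethyl-3,5-bis(triethylsilyloxy)octa-1,7-dien-1-yl]-9-borabicyclo[3.3.1]nonane (boron on C7', bromine on C6', cis) | B1(/C=C(\Br)[C@@](C)(O[Si](CC)(CC)CC)C[C@H](O[Si](CC)(CC)CC)CC(C)=C)C2CCCC1CCC2
F2 | step 19 | acyclic 6'-bromo precursor of 26: the C30 chain of 19 bonded through C8' to C7' of the (Z)-2-bromoalkene from 25 (C8' cis to Br, isopropenyl group still open) | CC1=C[C@@H](O[Si](C)(C)C(C)(C)C)CC(C)(C)\C1=C/C=C(C)/C=C/C=C(C)/C=C/C=C/C(C)=C/C=C/C(C)=C/C=C(\Br)[C@@](C)(O[Si](CC)(CC)CC)C[C@H](O[Si](CC)(CC)CC)CC(C)=C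
F3 | step 7 | 9-[(1Z,3Z,5S)-2-bromo-5-(tert-butyldimethylsilyloxy)-3,7-dimethylocta-1,3,7-trien-1-yl]-9-borabicyclo[3.3.1]nonane (boron on C7, bromine on C6, cis) | B1(/C=C(\Br)/C(C)=C\[C@@H](O[Si](C)(C)C(C)(C)C)CC(C)=C)C2CCCC1CCC2
F4 | step 7 | diethyl [(2E,4Z,6Z,8S)-5-bromo-8-(tert-butyldimethylsilyloxy)-2,6,10-trimethylundeca-2,4,6,10-tetraen-1-yl]phosphonate | CCOP(=O)(OCC)C/C(C)=C/C=C(\Br)/C(C)=C\[C@@H](O[Si](C)(C)C(C)(C)C)CC(C)=C
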